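The lactone C7–O bond and the cyclopropane C8–C10 bond are disconnected together, copying the presumed biosynthesis of cyclopropyl oxylipin lactones. The key step exploits the O–C7–C8(–C9–)C10–C11–O array: C7 of the oxocan-2-one ring is a cyclopropylcarbinyl carbon and C11, on the other flank of the C8–C9–C10 ring, carries a hydroxyl. In one operation a Lewis acid opens a (10R,11R)-epoxy alcohol, the (7E)-alkene closes the cyclopropane, and the tert-butyl ester carbonyl captures the C7 cation, closing the eight-membered lactone and setting C7, C8 and C10. The precursor is an acyclic tert-butyl epoxy alkenoate; the side chain follows by Julia–Kocienski olefination.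

Key step: step 5

Numbering used throughout: C1 is the lactone carbonyl carbon, C7 the lactone carbinol carbon, C8–C9–C10 the cyclopropane (C9 is its CH2), C11 and C14 the carbinol carbons, C22 the terminal methyl; the target is (7R,8R,10R,11R,14S).
Assumption: compound 4 is used as the racemate, because its stereocentre is destroyed in step 3.

Step 1
Reactants: 1 oct-7-ynoic acid
Product: 2 tert-butyl oct-7-ynoate
Conditions: tert-butyl 2,2,2-trichloroacetimidate (2 equiv), BF3·OEt2 (cat.), CH2Cl2/cyclohexane, 23 °C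
Reagents that add atoms: tert-butyl 2,2,2-trichloroacetimidate, CC(C)(C)OC(=N)C(Cl)(Cl)Cl
Why: Acid-catalysed O-tert-butylation of the carboxylic acid by the trichloroacetimidate should give the ester without touching the terminal alkyne.

Step 2
Reactants: 2 tert-butyl oct-7-ynoate
Product: 3 tert-butyl (7E)-8-(4,4,5,5-tetramethyl-1,3,2-dioxaborolan-2-yl)oct-7-enoate
Conditions: pinacolborane (1.2 equiv), Cp2Zr(H)Cl (5 mol%), Et3N (10 mol%), neat, 60 °C
Reagents that add atoms: pinacolborane, B1OC(C)(C)C(C)(C)O1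
Why: Zirconocene-hydride-catalysed hydroboration of a terminal alkyne is a syn, anti-Markovnikov addition and should give only the (E)-alkenylboronate.

Step 3
Reactants: 3 tert-butyl (7E)-8-(4,4,5,5-tetramethyl-1,3,2-dioxaborolan-2-yl)oct-7-enoate; 4 2-vinyloxirane
Product: 5 tert-butyl (7E,10E)-12-hydroxydodeca-7,10-dienoate
Conditions: Pd(PPh3)4 (5 mol%), THF/H2O 10:1, 40 °C
Reagents that add atoms: none
Why: Zerovalent palladium opens the vinyl epoxide to a π-allyl complex whose alkoxide activates boron, and alkenyl transfer with reductive elimination at the unsubstituted allyl terminus (Suzuki–Miyaura-type 1,4-coupling) should give the linear (10E)-allylic alcohol with retention of the (7E) geometry.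

Step 4
Reactants: 5 tert-butyl (7E,10E)-12-hydroxydodeca-7,10-dienoate
Product: 6 tert-butyl (7E)-9-[(2R,3R)-3-(hydroxymethyl)oxiran-2-yl]non-7-enoate
Conditions: Ti(OiPr)4 (10 mol%), D-(−)-diisopropyl tartrate (12 mol%), t-BuOOH (2 equiv), 4 Å molecular sieves, CH2Cl2, −20 °C
Reagents that add atoms: tert-butyl hydroperoxide, CC(C)(C)OO
Why: Sharpless asymmetric epoxidation acts only on the allylic alcohol alkene, and the D-(−)-tartrate ligand directs oxygen to the face that gives the (2R,3R)-epoxy alcohol (C10 and C11 set by the reagent), leaving the isolated C7=C8 alkene untouched.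

Step 5
Reactants: 6 tert-butyl (7E)-9-[(2R,3R)-3-(hydroxymethyl)oxiran-2-yl]non-7-enoate
Product: 7 (8R)-8-[(1R,2R)-2-[(1S)-1,2-dihydroxyethyl]cyclopropyl]oxocan-2-one
Conditions: Sc(OTf)3 (10 mol%), CH2Cl2/(CF3)2CHOH 4:1, 6 added by syringe pump to 2 mM, −20 → 0 °C
Reagents that add atoms: none
Why: Proposed new method: Sc(OTf)3 chelated by the epoxy alcohol polarises the C10–O bond, the (7E)-alkene attacks C10 from the rear through C8 (homoallyl to cyclopropylcarbinyl participation, as in the i-steroid rearrangement and in epoxide-initiated cation–olefin cyclisations), and the C7 cation is captured by the carbonyl oxygen of the tert-butyl ester, whose dialkoxycarbenium ion then sheds 2-methylpropene irreversibly. The closest known reaction types are the cation-triggered formation of cyclopropyl δ-lactones from homoallylic precursors in related marine oxylipins and electrophile-induced lactonisation to eight-membered rings (iodolactonisation); the new element is capture of a cyclopropylcarbinyl cation in an eight-membered ring. The cyclopropane closes 3-exo-tet at the epoxide carbon C10, and the lactone closes by 8-exo attack of the carbonyl oxygen on the trigonal C7. C10 is set by inversion at the (10R)-epoxide carbon, C11 is carried over unchanged from step 4, C8 by the trans arrangement of the two ring substituents in the 3-exo transition state, and C7 by anti addition across the (E)-alkene (oxygen enters opposite the new C8–C10 bond). The step needs opening at C10 and not C11 (secured by the chelate, the electron-poor C11 and three- versus four-ring closure), capture before the cation rotates or loses a proton (secured by the unsymmetrically bridged cation and the built-in nucleophile), and ring closure over oligomerisation (secured by high dilution in poorly nucleophilic hexafluoroisopropanol).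

Step 6
Reactants: 7 (8R)-8-[(1R,2R)-2-[(1S)-1,2-dihydroxyethyl]cyclopropyl]oxocan-2-one
Product: 8 (8R)-8-[(1R,2R)-2-[(1S)-1,2-bis(triethylsilyloxy)ethyl]cyclopropyl]oxocan-2-one
Conditions: Et3SiCl (2.5 equiv), imidazole (5 equiv), DMAP (cat.), CH2Cl2, 0 → 23 °C
Reagents that add atoms: chlorotriethylsilane, CC[Si](Cl)(CC)CC
Why: Silylation with silyl chloride and imidazole should protect both hydroxyls as triethylsilyl ethers and leave the lactone alone.

Step 7
Reactants: 8 (8R)-8-[(1R,2R)-2-[(1S)-1,2-bis(triethylsilyloxy)ethyl]cyclopropyl]oxocan-2-one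
Product: 9 (2S)-2-[(1R,2R)-2-[(2R)-8-oxooxocan-2-yl]cyclopropyl]-2-(triethylsilyloxy)acetaldehyde
Conditions: (COCl)2 (4 equiv), DMSO (8 equiv), CH2Cl2, −78 → −40 °C; then Et3N (10 equiv), −78 → 0 °C
Reagents that add atoms: none
Why: Under Swern conditions the activated DMSO species cleaves and oxidises the unhindered primary triethylsilyl ether directly while the secondary one survives (chemoselective Swern oxidation of a primary silyl ether), and the low temperature should prevent epimerisation at C11.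

Step 8
Reactants: 10 (2S)-2-(chloromethyl)oxirane
Product: 11 (2S)-1-chloro-5-(trimethylsilyl)pent-4-yn-2-ol
Conditions: ethynyltrimethylsilane, n-BuLi, THF, −78 °C; then BF3·OEt2, then 10, −78 °C; aqueous work-up
Reagents that add atoms: ethynyltrimethylsilane, C#C[Si](C)(C)C
Why: BF3-promoted opening of the epoxide at its CH2 terminus by the lithium acetylide (epoxide alkynylation) breaks no bond to the stereocentre, so the (S)-chlorohydrin follows from the (S)-epoxide.

Step 9
Reactants: 11 (2S)-1-chloro-5-(trimethylsilyl)pent-4-yn-2-ol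
Product: 14 (2S)-1-[(1-phenyl-1H-tetrazol-5-yl)sulfanyl]pent-4-yn-2-ol, via silylated epoxide 12 (not isolated), via desilylated epoxide 13 (not isolated)
Conditions: K2CO3 (2.5 equiv), 1-phenyl-1H-tetrazole-5-thiol (1.1 equiv), MeOH, 23 → 50 °C
Reagents that add atoms: 1-phenyl-1H-tetrazole-5-thiol, SC1=NN=NN1c1ccccc1
Why: Carbonate in methanol closes the chlorohydrin to the terminal epoxide and cleaves the alkynyl C–Si bond, and the thiolate then opens the epoxide at CH2 (SN2), so the carbinol configuration is retained.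

Step 10
Reactants: 14 (2S)-1-[(1-phenyl-1H-tetrazol-5-yl)sulfanyl]pent-4-yn-2-ol
Product: 15 5-{[(2S)-2-(tert-butyldimethylsilyloxy)pent-4-yn-1-yl]sulfanyl}-1-phenyl-1H-tetrazole
Conditions: t-BuMe2SiCl (1.3 equiv), imidazole (2.5 equiv), DMF, 23 °C
Reagents that add atoms: tert-butylchlorodimethylsilane, CC(C)(C)[Si](C)(C)Cl
Why: Silyl ether formation protects the secondary alcohol that would otherwise interfere with the later sulfone metalation.

Step 11
Reactants: 15 5-{[(2S)-2-(tert-butyldimethylsilyloxy)pent-4-yn-1-yl]sulfanyl}-1-phenyl-1H-tetrazole; 16 1-bromopent-2-yne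
Product: 17 5-{[(2S)-2-(tert-butyldimethylsilyloxy)deca-4,7-diyn-1-yl]sulfanyl}-1-phenyl-1H-tetrazole
Conditions: CuI (1 equiv), Cs2CO3 (1 equiv), DMF, 23 °C
Reagents that add atoms: none
Why: Copper-mediated coupling of a terminal alkyne with a propargylic bromide under mild carbonate base should give the skipped diyne without isomerisation to allenes.

Step 12
Reactants: 17 5-{[(2S)-2-(tert-butyldimethylsilyloxy)deca-4,7-diyn-1-yl]sulfanyl}-1-phenyl-1H-tetrazole
Product: 18 5-{[(2S)-2-(tert-butyldimethylsilyloxy)deca-4,7-diyn-1-yl]sulfonyl}-1-phenyl-1H-tetrazole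
Conditions: (NH4)6Mo7O24·4H2O (10 mol%), 30% H2O2 (excess), EtOH, 0 → 23 °C
Reagents that add atoms: hydrogen peroxide, OO
Why: Molybdate-catalysed peroxide oxidation takes the sulfide to the sulfone and does not attack alkynes or the silyl ether.

Step 13
Reactants: 18 5-{[(2S)-2-(tert-butyldimethylsilyloxy)deca-4,7-diyn-1-yl]sulfonyl}-1-phenyl-1H-tetrazole
Product: 19 5-{[(2S,4Z,7Z)-2-(tert-butyldimethylsilyloxy)deca-4,7-dien-1-yl]sulfonyl}-1-phenyl-1H-tetrazole
Conditions: H2 (1 atm), Pd/CaCO3 poisoned with Pb(OAc)2, quinoline, EtOAc, 23 °C, stopped at 2 equiv H2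
Reagents that add atoms: none
Why: Lindlar semihydrogenation adds hydrogen syn to each alkyne and should give the (4Z,7Z)-diene, with quinoline and uptake control guarding against over-reduction.

Step 14
Reactants: 19 5-{[(2S,4Z,7Z)-2-(tert-butyldimethylsilyloxy)deca-4,7-dien-1-yl]sulfonyl}-1-phenyl-1H-tetrazole; 9 (2S)-2-[(1R,2R)-2-[(2R)-8-oxooxocan-2-yl]cyclopropyl]-2-(triethylsilyloxy)acetaldehyde
Product: 20 (8R)-8-[(1R,2R)-2-[(1R,2E,4S,6Z,9Z)-4-(tert-butyldimethylsilyloxy)-1-(triethylsilyloxy)dodeca-2,6,9-trien-1-yl]cyclopropyl]oxocan-2-one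
Conditions: 19 (1.3 equiv), KN(SiMe3)2 (1.25 equiv), DME, −78 °C, 20 min; then 9, −78 → −20 °C
Reagents that add atoms: none
Why: Julia–Kocienski olefination of the metalated phenyltetrazolyl sulfone with the aldehyde (addition, Smiles rearrangement, loss of SO2) should give the (12E)-alkene, and the aldehyde is far more electrophilic than the lactone.

Step 15
Reactants: 20 (8R)-8-[(1R,2R)-2-[(1R,2E,4S,6Z,9Z)-4-(tert-butyldimethylsilyloxy)-1-(triethylsilyloxy)dodeca-2,6,9-trien-1-yl]cyclopropyl]oxocan-2-one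
Product: 21 (8R)-8-[(1R,2R)-2-[(1R,2E,4S,6Z,9Z)-1,4-dihydroxydodeca-2,6,9-trien-1-yl]cyclopropyl]oxocan-2-one
Conditions: HF·pyridine, excess pyridine, THF, 0 → 23 °C
Reagents that add atoms: none
Why: Pyridine-buffered fluoride desilylation should remove both silyl ethers without ionising the allylic cyclopropylcarbinyl alcohol at C11 or opening the lactone.

Compound list
1 | oct-7-ynoic acid | C#CCCCCCC(=O)O | starting material
2 | tert-butyl oct-7-ynoate | C#CCCCCCC(=O)OC(C)(C)C | intermediate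
3 | tert-butyl (7E)-8-(4,4,5,5-tetramethyl-1,3,2-dioxaborolan-2-yl)oct-7-enoate | CC(C)(C)OC(=O)CCCCC/C=C/B1OC(C)(C)C(C)(C)O1 | intermediate
4 | 2-vinyloxirane (racemic butadiene monoxide) | C=CC1CO1 | starting material
5 | tert-butyl (7E,10E)-12-hydroxydodeca-7,10-dienoate | CC(C)(C)OC(=O)CCCCC/C=C/C/C=C/CO | intermediate
6 | tert-butyl (7E)-9-[(2R,3R)-3-(hydroxymethyl)oxiran-2-yl]non-7-enoate | CC(C)(C)OC(=O)CCCCC/C=C/C[C@H]1O[C@@H]1CO | intermediate
7 | (8R)-8-[(1R,2R)-2-[(1S)-1,2-dihydroxyethyl]cyclopropyl]oxocan-2-one | OC[C@@H](O)[C@@H]1C[C@H]1[C@H]1CCCCCC(=O)O1 | intermediate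
8 | (8R)-8-[(1R,2R)-2-[(1S)-1,2-bis(triethylsilyloxy)ethyl]cyclopropyl]oxocan-2-one | CC[Si](CC)(CC)OC[C@@H](O[Si](CC)(CC)CC)[C@@H]1C[C@H]1[C@H]1CCCCCC(=O)O1 | intermediate
9 | (2S)-2-[(1R,2R)-2-[(2R)-8-oxooxocan-2-yl]cyclopropyl]-2-(triethylsilyloxy)acetaldehyde | O=C[C@@H](O[Si](CC)(CC)CC)[C@@H]1C[C@H]1[C@H]1CCCCCC(=O)O1 | intermediate
10 | (2S)-2-(chloromethyl)oxirane ((S)-epichlorohydrin) | ClC[C@@H]1CO1 | starting material
11 | (2S)-1-chloro-5-(trimethylsilyl)pent-4-yn-2-ol | ClC[C@@H](O)CC#C[Si](C)(C)C | intermediate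
12 | (2S)-2-[3-(trimethylsilyl)prop-2-yn-1-yl]oxirane | C[Si](C)(C)C#CC[C@H]1CO1 | intermediate (not isolated)
13 | (2S)-2-(prop-2-yn-1-yl)oxirane | C#CC[C@H]1CO1 | intermediate (not isolated)
14 | (2S)-1-[(1-phenyl-1H-tetrazol-5-yl)sulfanyl]pent-4-yn-2-ol | C#CC[C@H](O)CSC1=NN=NN1c1ccccc1 | intermediate
15 | 5-{[(2S)-2-(tert-butyldimethylsilyloxy)pent-4-yn-1-yl]sulfanyl}-1-phenyl-1H-tetrazole | C#CC[C@H](O[Si](C)(C)C(C)(C)C)CSC1=NN=NN1c1ccccc1 | intermediate
16 | 1-bromopent-2-yne | CCC#CCBr | starting material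
17 | 5-{[(2S)-2-(tert-butyldimethylsilyloxy)deca-4,7-diyn-1-yl]sulfanyl}-1-phenyl-1H-tetrazole | CCC#CCC#CC[C@H](O[Si](C)(C)C(C)(C)C)CSC1=NN=NN1c1ccccc1 | intermediate
18 | 5-{[(2S)-2-(tert-butyldimethylsilyloxy)deca-4,7-diyn-1-yl]sulfonyl}-1-phenyl-1H-tetrazole | CCC#CCC#CC[C@H](O[Si](C)(C)C(C)(C)C)CS(=O)(=O)C1=NN=NN1c1ccccc1 | intermediate
19 | 5-{[(2S,4Z,7Z)-2-(tert-butyldimethylsilyloxy)deca-4,7-dien-1-yl]sulfonyl}-1-phenyl-1H-tetrazole | CC/C=C\C/C=C\C[C@H](O[Si](C)(C)C(C)(C)C)CS(=O)(=O)C1=NN=NN1c1ccccc1 | intermediate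
20 | (8R)-8-[(1R,2R)-2-[(1R,2E,4S,6Z,9Z)-4-(tert-butyldimethylsilyloxy)-1-(triethylsilyloxy)dodeca-2,6,9-trien-1-yl]cyclopropyl]oxocan-2-one | CC/C=C\C/C=C\C[C@H](O[Si](C)(C)C(C)(C)C)/C=C/[C@@H](O[Si](CC)(CC)CC)[C@@H]1C[C@H]1[C@H]1CCCCCC(=O)O1 | intermediate
21 | (8R)-8-[(1R,2R)-2-[(1R,2E,4S,6Z,9Z)-1,4-dihydroxydodeca-2,6,9-trien-1-yl]cyclopropyl]oxocan-2-one | CC/C=C\C/C=C\C[C@H](O)/C=C/[C@@H](O)[C@@H]1C[C@H]1[C@H]1CCCCCC(=O)O1 | target

Total step count: 15. Longest linear sequence: 9 steps (steps 1–7, 14 and 15).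

Steps most likely to fail

Step 5 (proposed new method). The C7 cyclopropylcarbinyl cation may be consumed by proton loss to a vinylcyclopropane, by intermolecular capture (oligomers), or by capture on both faces before the eight-membered ring closes. The fallback uses known chemistry only, closes the ring at the acyl C–O bond instead, sets out from 1 and comes back at 7. Mercury-catalysed Markovnikov hydration with concurrent Fischer esterification (HgSO4, H2SO4, MeOH/H2O) should give methyl 7-oxooctanoate F1. Its kinetic lithium enolate (LiN(iPr)2, −78 °C) is condensed with (R)-2,3-O-isopropylideneglyceraldehyde and dehydrated (MsCl, Et3N, then DBU) to methyl (8E)-9-[(4S)-2,2-dimethyl-1,3-dioxolan-4-yl]-7-oxonon-8-enoate F2. Corey–Bakshi–Shibata reduction with the (S)-oxazaborolidine should give methyl (7R,8E)-9-[(4S)-2,2-dimethyl-1,3-dioxolan-4-yl]-7-hydroxynon-8-enoate F3. Hydroxyl-directed Simmons–Smith cyclopropanation (Et2Zn, CH2I2, CH2Cl2) delivers CH2 syn to the C7 hydroxyl and should give methyl (7R)-7-[(1R,2R)-2-[(4S)-2,2-dimethyl-1,3-dioxolan-4-yl]cyclopropyl]-7-hydroxyheptanoate F4. Saponification (LiOH) gives (7R)-7-[(1R,2R)-2-[(4S)-2,2-dimethyl-1,3-dioxolan-4-yl]cyclopropyl]-7-hydroxyheptanoic acid F5. Yamaguchi lactonisation at high dilution (2,4,6-trichlorobenzoyl chloride, Et3N, then DMAP, toluene, 80 °C) gives (8R)-8-[(1R,2R)-2-[(4S)-2,2-dimethyl-1,3-dioxolan-4-yl]cyclopropyl]oxocan-2-one F6. Aqueous acetic acid then removes the acetonide to give 7.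

Step 14. The metalated sulfone may expel its β-silyloxide, the E selectivity may erode, or the base may epimerise the α-silyloxy aldehyde at C11. The fallback builds the side chain linearly, sets out from 9 and comes back at 21. Wittig reaction with (triphenylphosphoranylidene)acetaldehyde should give (2E,4R)-4-[(1R,2R)-2-[(2R)-8-oxooxocan-2-yl]cyclopropyl]-4-(triethylsilyloxy)but-2-enal F7. Catalytic asymmetric propargylation (allenylboronic acid pinacol ester, chiral BINOL-derived phosphoric acid, enantiomer chosen to deliver the 14S carbinol) should give (8R)-8-[(1R,2R)-2-[(1R,2E,4S)-4-hydroxy-1-(triethylsilyloxy)hept-2-en-6-yn-1-yl]cyclopropyl]oxocan-2-one F8. Copper-mediated coupling with 16 (CuI, Cs2CO3, DMF) gives (8R)-8-[(1R,2R)-2-[(1R,2E,4S)-4-hydroxy-1-(triethylsilyloxy)dodec-2-ene-6,9-diyn-1-yl]cyclopropyl]oxocan-2-one F9. Lindlar semihydrogenation gives (8R)-8-[(1R,2R)-2-[(1R,2E,4S,6Z,9Z)-4-hydroxy-1-(triethylsilyloxy)dodeca-2,6,9-trien-1-yl]cyclopropyl]oxocan-2-one F10. Desilylation under the conditions of step 15 gives 21.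

Step 3. Coupling may occur at the internal allyl terminus (branched alcohol), the new C10=C11 geometry may erode, or the boronate may protodeboronate. The fallback fixes the geometry and the linear connectivity in the electrophile, sets out from 3 and comes back at 5. Suzuki–Miyaura alkenyl–allyl coupling with (E)-(4-bromobut-2-en-1-yl)oxy(tert-butyl)dimethylsilane (Pd(PPh3)4, aqueous K3PO4, THF) should give tert-butyl (7E,10E)-12-(tert-butyldimethylsilyloxy)dodeca-7,10-dienoate F11. Desilylation with Bu4NF in THF then gives 5.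

Further compounds
F1 | step 5 | methyl 7-oxooctanoate | COC(=O)CCCCCC(C)=O
F2 | step 5 | methyl (8E)-9-[(4S)-2,2-dimethyl-1,3-dioxolan-4-yl]-7-oxonon-8-enoate | COC(=O)CCCCCC(=O)/C=C/[C@H]1COC(C)(C)O1
F3 | step 5 | methyl (7R,8E)-9-[(4S)-2,2-dimethyl-1,3-dioxolan-4-yl]-7-hydroxynon-8-enoate | COC(=O)CCCCC[C@@H](O)/C=C/[C@H]1COC(C)(C)O1
F4 | step 5 | methyl (7R)-7-[(1R,2R)-2-[(4S)-2,2-dimethyl-1,3-dioxolan-4-yl]cyclopropyl]-7-hydroxyheptanoate | COC(=O)CCCCC[C@@H](O)[C@@H]1C[C@H]1[C@H]1COC(C)(C)O1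
F5 | step 5 | (7R)-7-[(1R,2R)-2-[(4S)-2,2-dimethyl-1,3-dioxolan-4-yl]cyclopropyl]-7-hydroxyheptanoic acid | OC(=O)CCCCC[C@@H](O)[C@@H]1C[C@H]1[C@H]1COC(C)(C)O1
F6 | step 5 | (8R)-8-[(1R,2R)-2-[(4S)-2,2-dimethyl-1,3-dioxolan-4-yl]cyclopropyl]oxocan-2-one | CC1(C)OC[C@@H](O1)[C@@H]1C[C@H]1[C@H]1CCCCCC(=O)O1
F7 | step 14 | (2E,4R)-4-[(1R,2R)-2-[(2R)-8-oxooxocan-2-yl]cyclopropyl]-4-(triethylsilyloxy)but-2-enal | O=C/C=C/[C@@H](O[Si](CC)(CC)CC)[C@@H]1C[C@H]1[C@H]1CCCCCC(=O)O1
F8 | step 14 | (8R)-8-[(1R,2R)-2-[(1R,2E,4S)-4-hydroxy-1-(triethylsilyloxy)hept-2-en-6-yn-1-yl]cyclopropyl]oxocan-2-one | C#CC[C@H](O)/C=C/[C@@H](O[Si](CC)(CC)CC)[C@@H]1C[C@H]1[C@H]1CCCCCC(=O)O1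
F9 | step 14 | (8R)-8-[(1R,2R)-2-[(1R,2E,4S)-4-hydroxy-1-(triethylsilyloxy)dodec-2-ene-6,9-diyn-1-yl]cyclopropyl]oxocan-2-one | CCC#CCC#CC[C@H](O)/C=C/[C@@H](O[Si](CC)(CC)CC)[C@@H]1C[C@H]1[C@H]1CCCCCC(=O)O1
F10 | step 14 | (8R)-8-[(1R,2R)-2-[(1R,2E,4S,6Z,9Z)-4-hydroxy-1-(triethylsilyloxy)dodeca-2,6,9-trien-1-yl]cyclopropyl]oxocan-2-one | CC/C=C\C/C=C\C[C@H](O)/C=C/[C@@H](O[Si](CC)(CC)CC)[C@@H]1C[C@H]1[C@H]1CCCCCC(=O)O1
F11 | step 3 | tert-butyl (7E,10E)-12-(tert-butyldimethylsilyloxy)dodeca-7,10-dienoate | CC(C)(C)OC(=O)CCCCC/C=C/C/C=C/CO[Si](C)(C)C(C)(C)C
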